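**Retrosynthetic overview**
1. C2–C3 is made last by a Pd/Cu Sonogashira coupling on a (Z)-alkenyl chloride that is installed at the outset by a Pd Kumada coupling (C4–C5) and carried through the whole route.
2. The oxocane (ring B, O on C6/C12) comes from a cis-2,5-disubstituted 3-chlorotetrahydrofuran (ring A, O on C6/C9) by a bromonium-triggered ring expansion that also sets C9–Cl, C12–O and C13–Br.
3. Ring A comes from a chlorohydrin aldol union (C7–C8) of fragment A (C3–C7 α-chloro aldehyde) and fragment B (C8–C15 methyl ketone), then syn-reduction, a transient oxirane, 5-endo closure and inversion to C7–Cl.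
4. Fragment B comes from a Cu-catalysed alkenyl-Grignard opening of a resolved glycidic ester (C11–C12); fragment A from an acrolein-derived Grignard reagent, a (Z)-dihaloethene and organocatalytic α-chlorination.
5. Ring order: oxirane (transient) → tetrahydrofuran ring A → oxocane ring B.

Assumptions: C1–C15 are the carbons of the target chain (C1 = alkyne CH, ring oxygen on C6 and C12); where a chiral catalyst is named, the enantiomer meant is the one that gives the stated configuration. No step has been run; the route is a proposal.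

Step 1
Reactants: 1 prop-2-enal (acrolein)
Product: 2 2-(2-bromoethyl)-1,3-dioxolane
Conditions: HBr (gas), CH2Cl2, 0 °C; then ethane-1,2-diol, TsOH (cat.), 25 °C
Reagents that add atoms: hydrogen bromide, Br; ethane-1,2-diol, OCCO
Why: Conjugate hydrobromination of the enal and acid-catalysed acetalisation give the bromo acetal whose Grignard reagent carries C5–C7 with the aldehyde masked.

Step 2
Reactants: 2 2-(2-bromoethyl)-1,3-dioxolane; 3 (Z)-1,2-dichloroethene
Product: 5 2-[(3Z)-4-chlorobut-3-en-1-yl]-1,3-dioxolane, via Grignard reagent 4 (not isolated)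
Conditions: Mg, THF, 25 °C; then 3 (3 equiv), Pd(PPh3)4 (3 mol %), THF, 25 °C
Reagents that add atoms: none
Why: Kumada coupling: zerovalent palladium inserts into one C–Cl bond of the dihaloalkene with retention and the remaining alkenyl chloride is far less reactive, so mono-coupling forms C4–C5 and fixes the Z geometry of C3=C4.

Step 3
Reactants: 5 2-[(3Z)-4-chlorobut-3-en-1-yl]-1,3-dioxolane
Product: 6 (4Z)-5-chloropent-4-enal
Conditions: 2 M HCl, THF, 40 °C
Reagents that add atoms: water, O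
Why: Acid-catalysed acetal hydrolysis; the alkenyl chloride is inert to aqueous acid.

Step 4
Reactants: 6 (4Z)-5-chloropent-4-enal
Product: 7 (2S,4Z)-2,5-dichloropent-4-enal
Conditions: N-chlorosuccinimide, (2R,5R)-2,5-diphenylpyrrolidine (10 mol %), CH2Cl2, 0 °C; used without chromatography
Reagents that add atoms: N-chlorosuccinimide, O=C1CCC(=O)N1Cl
Why: Enamine organocatalytic α-chlorination: the C2-symmetric pyrrolidine shields one enamine face, so chlorine is delivered to give the (S) centre at C6.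

Step 5
Reactants: 8 but-1-yne
Product: 10 (1E)-1-iodobut-1-ene, via alkenylzirconocene 9 (not isolated)
Conditions: Cp2Zr(H)Cl, THF, 25 °C; then N-iodosuccinimide, 0 °C
Reagents that add atoms: N-iodosuccinimide, O=C1CCC(=O)N1I
Why: Syn hydrozirconation of the terminal alkyne followed by iododezirconation with retention gives the E alkenyl iodide.

Step 6
Reactants: 11 methyl oxirane-2-carboxylate (racemic methyl glycidate)
Product: 12 methyl (2S)-oxirane-2-carboxylate
Conditions: (R,R)-(salen)Co(OAc) [cobalt acetate complex of N,N'-bis(3,5-di-tert-butylsalicylidene)cyclohexane-1,2-diamine] (0.5 mol %), H2O (0.55 equiv), THF, 0 to 25 °C; distillation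
Reagents that add atoms: none
Why: Jacobsen hydrolytic kinetic resolution: the chiral cobalt salen catalyst hydrolyses the (R)-epoxide selectively and leaves the (S)-ester, whose stereocentre becomes C10.

Step 7
Reactants: 10 (1E)-1-iodobut-1-ene; 12 methyl (2S)-oxirane-2-carboxylate
Product: 14 methyl (2S,4E)-2-hydroxyhept-4-enoate, via alkenylmagnesium chloride 13 (not isolated)
Conditions: i-PrMgCl·LiCl (1.05 equiv), THF, 25 °C; then CuBr·SMe2 (10 mol %), 12, THF, −40 °C; aq. NH4Cl
Reagents that add atoms: none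
Why: Iodine–magnesium exchange with retention of alkene geometry, then copper-catalysed SN2 opening of the epoxide at its CH2 terminus, forms C11–C12 without touching the stereocentre.

Step 8
Reactants: 14 methyl (2S,4E)-2-hydroxyhept-4-enoate
Product: 15 methyl (2S,4E)-2-[(tert-butyldimethylsilyl)oxy]hept-4-enoate
Conditions: t-BuMe2SiCl, imidazole, DMF, 25 °C
Reagents that add atoms: tert-butyl(chloro)dimethylsilane, CC(C)(C)[Si](C)(C)Cl
Why: Standard silylation of the secondary alcohol gives a non-participating ether that survives the enolate, hydride and phosphine steps.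

Step 9
Reactants: 15 methyl (2S,4E)-2-[(tert-butyldimethylsilyl)oxy]hept-4-enoate
Product: 17 (3S,5E)-3-[(tert-butyldimethylsilyl)oxy]oct-5-en-2-one, via Weinreb amide 16 (not isolated)
Conditions: MeNH(OMe)·HCl, i-PrMgCl, THF, −20 °C; then MeMgBr, 0 °C
Reagents that add atoms: methylmagnesium bromide, C[Mg]Br
Why: One-pot Weinreb amide formation and Grignard addition: the chelated tetrahedral intermediate stops at the methyl ketone and the α-stereocentre is not enolised at low temperature.

Step 10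
Reactants: 18 diethyl sulfide
Product: 19 bromodiethylsulfonium bromopentachloroantimonate (BDSB)
Conditions: Br2, SbCl5, 1,2-dichloroethane, −30 to 25 °C; crystallisation
Reagents that add atoms: bromine, BrBr; antimony pentachloride, Cl[Sb](Cl)(Cl)(Cl)Cl
Why: Bromination of the sulfide and bromide abstraction by the Lewis acid give a crystalline bromosulfonium salt, a source of electrophilic bromine with a weakly nucleophilic counter-ion.

Step 11
Reactants: 17 (3S,5E)-3-[(tert-butyldimethylsilyl)oxy]oct-5-en-2-one; 7 (2S,4Z)-2,5-dichloropent-4-enal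
Product: 21 (1Z,4S,5R,8S,10E)-8-[(tert-butyldimethylsilyl)oxy]-1,4-dichloro-5-hydroxytrideca-1,10-dien-7-one, via lithium enolate 20 (not isolated)
Conditions: LiN(i-Pr)2, THF, −78 °C; then 7, −78 °C, 15 min; AcOH quench
Reagents that add atoms: none
Why: Aldol addition of the kinetic methyl-ketone lithium enolate to the α-chloro aldehyde through a Cornforth-type transition state gives the 6,7-anti chlorohydrin (C7 R) and forms C7–C8.

Step 12
Reactants: 21 (1Z,4S,5R,8S,10E)-8-[(tert-butyldimethylsilyl)oxy]-1,4-dichloro-5-hydroxytrideca-1,10-dien-7-one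
Product: 22 (1Z,4S,5R,7S,8S,10E)-8-[(tert-butyldimethylsilyl)oxy]-1,4-dichlorotrideca-1,10-diene-5,7-diol
Conditions: Et2BOMe, NaBH4, THF/MeOH 4:1, −78 °C; MeOH co-evaporation
Reagents that add atoms: none
Why: Narasaka–Prasad reduction: external hydride attacks the six-membered boron chelate axially to give the 7,9-syn diol, which sets C9 (S).

Step 13
Reactants: 22 (1Z,4S,5R,7S,8S,10E)-8-[(tert-butyldimethylsilyl)oxy]-1,4-dichlorotrideca-1,10-diene-5,7-diol
Product: 24 (2S,3R,5S)-5-{(1S,3E)-1-[(tert-butyldimethylsilyl)oxy]hex-3-en-1-yl}-2-[(2Z)-3-chloroprop-2-en-1-yl]oxolan-3-ol, via epoxy alcohol 23 (not isolated)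
Conditions: KOt-Bu (1.05 equiv), THF, −20 °C; then camphorsulfonic acid (0.2 equiv), CH2Cl2, 0 to 25 °C
Reagents that add atoms: none
Why: Intramolecular Williamson reaction of the C7 alkoxide (inversion at C6) gives the trans-epoxide, and acid-catalysed 5-endo epoxide opening by the C9 hydroxyl (second inversion at C6) closes ring A as the 2,5-cis-2,3-trans tetrahydrofuran.

Step 14
Reactants: 24 (2S,3R,5S)-5-{(1S,3E)-1-[(tert-butyldimethylsilyl)oxy]hex-3-en-1-yl}-2-[(2Z)-3-chloroprop-2-en-1-yl]oxolan-3-ol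
Product: 25 tert-butyl{[(1S,3E)-1-{(2S,4S,5S)-4-chloro-5-[(2Z)-3-chloroprop-2-en-1-yl]oxolan-2-yl}hex-3-en-1-yl]oxy}dimethylsilane
Conditions: (n-Oct)3P, CCl4, toluene, 70 °C
Reagents that add atoms: tetrachloromethane, ClC(Cl)(Cl)Cl
Why: Appel reaction: chloride displaces the oxyphosphonium group by SN2 with inversion, placing chlorine on C7 (S) cis to the C6 side chain.

Step 15
Reactants: 25 tert-butyl{[(1S,3E)-1-{(2S,4S,5S)-4-chloro-5-[(2Z)-3-chloroprop-2-en-1-yl]oxolan-2-yl}hex-3-en-1-yl]oxy}dimethylsilane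
Product: 27 (1S,3E)-1-{(2S,4S,5S)-4-chloro-5-[(2Z)-3-chloroprop-2-en-1-yl]oxolan-2-yl}hex-3-en-1-yl acetate, via alcohol 26 (not isolated)
Conditions: n-Bu4NF, THF, 0 °C; then Ac2O, pyridine, 4-(dimethylamino)pyridine (cat.), 25 °C
Reagents that add atoms: acetic anhydride, CC(=O)OC(C)=O
Why: Fluoride desilylation and in situ acylation install the C10 acetate, which is the relay group of the next step and remains in the target.

Step 16
Reactants: 27 (1S,3E)-1-{(2S,4S,5S)-4-chloro-5-[(2Z)-3-chloroprop-2-en-1-yl]oxolan-2-yl}hex-3-en-1-yl acetate; 19 bromodiethylsulfonium bromopentachloroantimonate (BDSB)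
Product: 30 (2S,3S,5S,6S,8R)-8-[(1S)-1-bromopropyl]-3,5-dichloro-2-[(2Z)-3-chloroprop-2-en-1-yl]oxocan-6-yl acetate, via bicyclic oxonium ion 28 (not isolated), via acetoxonium ion 29 (not isolated)
Conditions: 19 (1.2 equiv), MeNO2, −25 °C, 10 min; then Et4NCl (3 equiv), −25 to 0 °C
Reagents that add atoms: tetraethylammonium chloride, CC[N+](CC)(CC)CC.[Cl-]
Why: Proposed new method: a bromoetherification-triggered tetrahydrofuran-to-oxocane ring expansion with acetate relay and chloride termination; Br+ transfer from 19 to the only electron-rich alkene is followed by 5-exo attack of the ring-A oxygen on C12 anti to bromine, the bromopropyl group taking the convex face of the cis-fused 1-oxoniabicyclo[3.3.0]octane 28 (this sets C12 R and C13 S), the C10 acetate carbonyl then opens the ring-fusion carbon C9 with inversion to give the ring-expanded dioxolanylium ion 29, and chloride opens 29 at C9 with a second inversion because C10 is shielded on the attacking face by the 1,3-cis bromopropyl group, so chlorine ends on C9 with net retention and the acetate stays on C10; the closest known reaction types are bromonium-induced tetrahydrofuran-to-oxocane ring expansions terminated by an internal carbonate and the chloride opening of acetoxonium ions used to convert diols into chlorohydrin acetates.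

Step 17
Reactants: 30 (2S,3S,5S,6S,8R)-8-[(1S)-1-bromopropyl]-3,5-dichloro-2-[(2Z)-3-chloroprop-2-en-1-yl]oxocan-6-yl acetate; 31 ethynyl(trimethyl)silane
Product: 32 (2S,3S,5S,6S,8R)-8-[(1S)-1-bromopropyl]-3,5-dichloro-2-[(2Z)-5-(trimethylsilyl)pent-2-en-4-yn-1-yl]oxocan-6-yl acetate
Conditions: PdCl2(PhCN)2 (5 mol %), CuI (10 mol %), piperidine, 25 °C
Reagents that add atoms: none
Why: Sonogashira coupling: oxidative addition of the alkenyl chloride to zerovalent palladium with retention and coupling with the copper acetylide forge C2–C3, while the unactivated secondary alkyl halides do not react at room temperature.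

Step 18
Reactants: 32 (2S,3S,5S,6S,8R)-8-[(1S)-1-bromopropyl]-3,5-dichloro-2-[(2Z)-5-(trimethylsilyl)pent-2-en-4-yn-1-yl]oxocan-6-yl acetate
Product: 33 (2S,3S,5S,6S,8R)-8-[(1S)-1-bromopropyl]-3,5-dichloro-2-[(2Z)-pent-2-en-4-yn-1-yl]oxocan-6-yl acetate (CNP0251465.4)
Conditions: n-Bu4NF, AcOH, THF, 0 °C
Reagents that add atoms: none
Why: Buffered fluoride protodesilylation of the alkynylsilane; acetic acid keeps the medium non-basic so that the acetate and the alkyl halides survive.

**Compound list**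
1 | prop-2-enal (acrolein) | C=CC=O | starting material
2 | 2-(2-bromoethyl)-1,3-dioxolane | BrCCC1OCCO1 | intermediate
3 | (Z)-1,2-dichloroethene | Cl/C=C\Cl | starting material
4 | [2-(1,3-dioxolan-2-yl)ethyl]magnesium bromide | Br[Mg]CCC1OCCO1 | intermediate
5 | 2-[(3Z)-4-chlorobut-3-en-1-yl]-1,3-dioxolane | Cl/C=C\CCC1OCCO1 | intermediate
6 | (4Z)-5-chloropent-4-enal | Cl/C=C\CCC=O | intermediate
7 | (2S,4Z)-2,5-dichloropent-4-enal | Cl/C=C\C[C@H](Cl)C=O | intermediate
8 | but-1-yne | CCC#C | starting material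
9 | [(1E)-but-1-en-1-yl]chlorozirconocene | CC/C=C/[Zr](Cl)(C1C=CC=C1)C1C=CC=C1 | intermediate
10 | (1E)-1-iodobut-1-ene | CC/C=C/I | intermediate
11 | methyl oxirane-2-carboxylate (racemic) | COC(=O)C1CO1 | starting material
12 | methyl (2S)-oxirane-2-carboxylate | COC(=O)[C@@H]1CO1 | intermediate
13 | [(1E)-but-1-en-1-yl]magnesium chloride | CC/C=C/[Mg]Cl | intermediate
14 | methyl (2S,4E)-2-hydroxyhept-4-enoate | COC(=O)[C@@H](O)C/C=C/CC | intermediate
15 | methyl (2S,4E)-2-[(tert-butyldimethylsilyl)oxy]hept-4-enoate | COC(=O)[C@@H](O[Si](C)(C)C(C)(C)C)C/C=C/CC | intermediate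
16 | (2S,4E)-2-[(tert-butyldimethylsilyl)oxy]-N-methoxy-N-methylhept-4-enamide | CON(C)C(=O)[C@@H](O[Si](C)(C)C(C)(C)C)C/C=C/CC | intermediate
17 | (3S,5E)-3-[(tert-butyldimethylsilyl)oxy]oct-5-en-2-one | CC(=O)[C@@H](O[Si](C)(C)C(C)(C)C)C/C=C/CC | intermediate
18 | diethyl sulfide | CCSCC | starting material
19 | bromodiethylsulfonium bromopentachloroantimonate (BDSB) | CC[S+](Br)CC.Cl[Sb-](Cl)(Cl)(Cl)(Cl)Br | intermediate
20 | lithium (3S,5E)-3-[(tert-butyldimethylsilyl)oxy]octa-1,5-dien-2-olate | [Li]OC(=C)[C@@H](O[Si](C)(C)C(C)(C)C)C/C=C/CC | intermediate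
21 | (1Z,4S,5R,8S,10E)-8-[(tert-butyldimethylsilyl)oxy]-1,4-dichloro-5-hydroxytrideca-1,10-dien-7-one (C6 S, C7 R, C10 S) | Cl/C=C\C[C@H](Cl)[C@H](O)CC(=O)[C@@H](O[Si](C)(C)C(C)(C)C)C/C=C/CC | intermediate
22 | (1Z,4S,5R,7S,8S,10E)-8-[(tert-butyldimethylsilyl)oxy]-1,4-dichlorotrideca-1,10-diene-5,7-diol | Cl/C=C\C[C@H](Cl)[C@H](O)C[C@H](O)[C@@H](O[Si](C)(C)C(C)(C)C)C/C=C/CC | intermediate
23 | (2S,3S,5E)-3-[(tert-butyldimethylsilyl)oxy]-1-{(2R,3R)-3-[(2Z)-3-chloroprop-2-en-1-yl]oxiran-2-yl}oct-5-en-2-ol | Cl/C=C\C[C@H]1O[C@@H]1C[C@H](O)[C@@H](O[Si](C)(C)C(C)(C)C)C/C=C/CC | intermediate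
24 | (2S,3R,5S)-5-{(1S,3E)-1-[(tert-butyldimethylsilyl)oxy]hex-3-en-1-yl}-2-[(2Z)-3-chloroprop-2-en-1-yl]oxolan-3-ol | Cl/C=C\C[C@@H]1O[C@@H](C[C@H]1O)[C@@H](O[Si](C)(C)C(C)(C)C)C/C=C/CC | intermediate
25 | tert-butyl{[(1S,3E)-1-{(2S,4S,5S)-4-chloro-5-[(2Z)-3-chloroprop-2-en-1-yl]oxolan-2-yl}hex-3-en-1-yl]oxy}dimethylsilane | Cl/C=C\C[C@@H]1O[C@@H](C[C@@H]1Cl)[C@@H](O[Si](C)(C)C(C)(C)C)C/C=C/CC | intermediate
26 | (1S,3E)-1-{(2S,4S,5S)-4-chloro-5-[(2Z)-3-chloroprop-2-en-1-yl]oxolan-2-yl}hex-3-en-1-ol | Cl/C=C\C[C@@H]1O[C@@H](C[C@@H]1Cl)[C@@H](O)C/C=C/CC | intermediate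
27 | (1S,3E)-1-{(2S,4S,5S)-4-chloro-5-[(2Z)-3-chloroprop-2-en-1-yl]oxolan-2-yl}hex-3-en-1-yl acetate | Cl/C=C\C[C@@H]1O[C@@H](C[C@@H]1Cl)[C@@H](OC(C)=O)C/C=C/CC | intermediate
28 | cis-fused 1-oxoniabicyclo[3.3.0]octane salt: ring oxygen of 27 bonded to C12 (R), bromine on C13 (S), counter-ion SbCl5Br | Cl/C=C\C[C@@H]1[O+]2[C@@H](C[C@@H]1Cl)[C@@H](OC(C)=O)C[C@@H]2[C@@H](Br)CC.Cl[Sb-](Cl)(Cl)(Cl)(Cl)Br | intermediate
29 | oxocane-fused 2-methyl-1,3-dioxolan-2-ylium salt (acetoxonium on C9 R and C10 S, cis-fused), counter-ion SbCl5Br | Cl/C=C\C[C@@H]1O[C@@H]([C@@H](Br)CC)C[C@@H]2[O+]=C(C)O[C@@H]2C[C@@H]1Cl.Cl[Sb-](Cl)(Cl)(Cl)(Cl)Br | intermediate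
30 | (2S,3S,5S,6S,8R)-8-[(1S)-1-bromopropyl]-3,5-dichloro-2-[(2Z)-3-chloroprop-2-en-1-yl]oxocan-6-yl acetate | Cl/C=C\C[C@@H]1O[C@@H]([C@@H](Br)CC)C[C@H](OC(C)=O)[C@@H](Cl)C[C@@H]1Cl | intermediate
31 | ethynyl(trimethyl)silane | C#C[Si](C)(C)C | starting material
32 | (2S,3S,5S,6S,8R)-8-[(1S)-1-bromopropyl]-3,5-dichloro-2-[(2Z)-5-(trimethylsilyl)pent-2-en-4-yn-1-yl]oxocan-6-yl acetate | C[Si](C)(C)C#C/C=C\C[C@@H]1O[C@@H]([C@@H](Br)CC)C[C@H](OC(C)=O)[C@@H](Cl)C[C@@H]1Cl | intermediate
33 | (2S,3S,5S,6S,8R)-8-[(1S)-1-bromopropyl]-3,5-dichloro-2-[(2Z)-pent-2-en-4-yn-1-yl]oxocan-6-yl acetate (C6 S, C7 S, C9 S, C10 S, C12 R, C13 S) | C#C/C=C\C[C@@H]1O[C@@H]([C@@H](Br)CC)C[C@H](OC(C)=O)[C@@H](Cl)C[C@@H]1Cl | target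

**Totals**
Total step count: 18.
Longest linear sequence: 12 steps (steps 1, 2, 3, 4, 11, 12, 13, 14, 15, 16, 17, 18; the two paths through steps 5 or 6, then 7, 8, 9 are equally long).

**Steps most likely to fail**

Step 16 (the proposed new step). Risks are halide capture of the oxonium ion before the acetate relays, and opening of the acetoxonium ion at C10 instead of C9. The fallback sets out from 25 and comes back at 30. Desilylation of 25 (n-Bu4NF, THF) gives alcohol 26, which is isolated and converted with Boc2O and 4-(dimethylamino)pyridine into the tert-butyl carbonate F1. Treatment with 19 in MeNO2 at −25 °C then follows the established carbonate-terminated ring expansion (the carbonate carbonyl opens C9, 2-methylpropene is lost) to give the oxocane-fused cyclic carbonate F2. K2CO3 in MeOH frees the cis-9,10-diol F3. The known diol-to-chlorohydrin-acetate protocol (MeC(OMe)3, pyridinium p-toluenesulfonate; then Me3SiCl, CH2Cl2) then generates the dioxolanylium ion in a separate, tunable step and gives 30; any 10-chloro-9-acetate regioisomer is removed by chromatography.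

Step 17. The unactivated alkenyl chloride may couple slowly, and piperidine may attack the acetate or the alkyl halides. The fallback sets out from 30 and comes back at 33. Ozonolysis (O3, CH2Cl2, −78 °C; then Me2S) cleaves the chloroalkene to the aldehyde F4. Peterson olefination with lithiated 1,3-bis(triisopropylsilyl)propyne (n-BuLi, THF, −78 °C) gives the (Z)-silyl enyne F5, and n-Bu4NF with AcOH removes the silyl group to give 33.

Step 11. The α-chloro aldehyde can epimerise or eliminate under the basic enolate, and two chiral partners must match. The fallback sets out from 17 and comes back at 21. LiN(i-Pr)2 then Me3SiCl (THF, −78 °C) gives the trimethylsilyl enol ether F6. Mukaiyama aldol addition of F6 to 7 with BF3·OEt2 in CH2Cl2 at −78 °C (open transition state, same anti sense, no basic enolate in contact with the aldehyde) gives 21.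

**Further compounds**
F1 | step 16 | tert-butyl (1S,3E)-1-{(2S,4S,5S)-4-chloro-5-[(2Z)-3-chloroprop-2-en-1-yl]oxolan-2-yl}hex-3-en-1-yl carbonate | Cl/C=C\C[C@@H]1O[C@@H](C[C@@H]1Cl)[C@@H](OC(=O)OC(C)(C)C)C/C=C/CC
F2 | step 16 | cis-fused 5,6-cyclic carbonate of (2S,3S,5R,6S,8R)-8-[(1S)-1-bromopropyl]-3-chloro-2-[(2Z)-3-chloroprop-2-en-1-yl]oxocane-5,6-diol | Cl/C=C\C[C@@H]1O[C@@H]([C@@H](Br)CC)C[C@@H]2OC(=O)O[C@@H]2C[C@@H]1Cl
F3 | step 16 | (2S,3S,5R,6S,8R)-8-[(1S)-1-bromopropyl]-3-chloro-2-[(2Z)-3-chloroprop-2-en-1-yl]oxocane-5,6-diol | Cl/C=C\C[C@@H]1O[C@@H]([C@@H](Br)CC)C[C@H](O)[C@H](O)C[C@@H]1Cl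
F4 | step 17 | (2S,3S,5S,6S,8R)-8-[(1S)-1-bromopropyl]-3,5-dichloro-2-(2-oxoethyl)oxocan-6-yl acetate | O=CC[C@@H]1O[C@@H]([C@@H](Br)CC)C[C@H](OC(C)=O)[C@@H](Cl)C[C@@H]1Cl
F5 | step 17 | (2S,3S,5S,6S,8R)-8-[(1S)-1-bromopropyl]-3,5-dichloro-2-[(2Z)-5-(triisopropylsilyl)pent-2-en-4-yn-1-yl]oxocan-6-yl acetate | CC(C)[Si](C(C)C)(C(C)C)C#C/C=C\C[C@@H]1O[C@@H]([C@@H](Br)CC)C[C@H](OC(C)=O)[C@@H](Cl)C[C@@H]1Cl
F6 | step 11 | (3S,5E)-3-[(tert-butyldimethylsilyl)oxy]-2-[(trimethylsilyl)oxy]octa-1,5-diene | C=C(O[Si](C)(C)C)[C@@H](O[Si](C)(C)C(C)(C)C)C/C=C/CC
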